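**Plan**

1. Numbering used throughout: C1 angelate carbinol, C2=C3 olefin (methyl on C3), C4 CH2, C5 veratrate carbinol, C6 fusion CH, C7 C(OH)(isopropyl), C8 and C9 CH2, C10 methyl-bearing fusion carbon. Ring A (seven-membered) is C1–C6 plus C10, ring B (five-membered) is C6–C10, and β is the face of the C10 methyl.
2. Enabling feature: the oxygenated C5 lies between C4 and C6 in ring A, so C4–C5–C6 is a 2-oxyallyl unit, C10–C1–C2–C3 is its diene partner and C7–C8–C9 is the tether. The C7 oxygen sits next to C6 and can be the leaving group (as an epoxide) that unmasks the cation.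
3. Retrosynthesis: the two esters are removed, C1–OH/C2=C3 is returned to a C1=C2 olefin and C5–OH to a ketone, then C3–C4 and C6–C10 are cut together to an acyclic epoxy enol silane. Its chain is cut at C6=C7 (ynoate plus isopropyl cuprate) and C8–C9 (Johnson–Claisen).
4. Forward: the chain is built linearly from crotonaldehyde; ring A and ring B then arise together in one (4+3) step; afterwards only C5, C1/C2=C3 and the esters are adjusted.
5. Stereochemistry: C7 comes from a Sharpless epoxidation with D-(−)-diethyl tartrate, the only external chiral source. C6, C10 and C3 follow from C7 in the cycloaddition, C5 from hydride delivery by the C7 hydroxyl, and C1 from epoxidation anti to the C10 methyl followed by anti opening.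

Key step: step 13

Assumption: metal alkoxides and alkenylmetal species that are only protonated on aqueous work-up are treated as salts of the numbered products and carry no numbers of their own.

**Route**

Step 1
Reactants: 1 (2E)-but-2-enal (crotonaldehyde); 2 prop-1-en-2-ylmagnesium bromide
Product: 3 (4E)-2-methylhexa-1,4-dien-3-ol (racemic)
Conditions: THF, −78 to 0 °C; then H2O
Reagents that add atoms: none
Why: Grignard 1,2-addition to the enal carbonyl should give the bis-allylic alcohol, whose carbinol centre is lost in the next step.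

Step 2
Reactants: 3 (4E)-2-methylhexa-1,4-dien-3-ol; 4 triethyl orthoacetate
Product: 7 ethyl (4E,6E)-4-methylocta-4,6-dienoate, via mixed orthoester 5 (not isolated), via ketene acetal 6 (not isolated)
Conditions: EtCO2H (5 mol %), excess 4, 140 °C, EtOH distilled off
Reagents that add atoms: none
Why: Johnson–Claisen rearrangement, in which the [3,3] shift should run through the unsubstituted CH2 terminus of the isopropenyl arm in a chair with the propenyl group equatorial, making the new C10=C1 bond E and leaving C2=C3 E.

Step 3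
Reactants: 7 ethyl (4E,6E)-4-methylocta-4,6-dienoate
Product: 8 (4E,6E)-4-methylocta-4,6-dienal
Conditions: i-Bu2AlH (1.05 equiv), CH2Cl2, −78 °C; then aq KNaC4H4O6 (potassium sodium tartrate)
Reagents that add atoms: none
Why: Partial reduction of an ester with i-Bu2AlH at −78 °C should stop at the aluminium hemiacetal, which releases the aldehyde on work-up.

Step 4
Reactants: 8 (4E,6E)-4-methylocta-4,6-dienal
Product: 9 (5E,7E)-5-methylnona-5,7-dien-1-yne
Conditions: dimethyl (1-diazo-2-oxopropyl)phosphonate, K2CO3, MeOH, 0 °C to rt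
Reagents that add atoms: dimethyl (1-diazo-2-oxopropyl)phosphonate, COP(=O)(OC)C(=[N+]=[N-])C(C)=O
Why: Seyferth–Gilbert homologation in its Ohira–Bestmann form should convert the enolisable aldehyde into the terminal alkyne under mild carbonate conditions that leave the diene untouched.

Step 5
Reactants: 9 (5E,7E)-5-methylnona-5,7-dien-1-yne
Product: 11 methyl (6E,8E)-6-methyldeca-6,8-dien-2-ynoate, via lithium acetylide 10 (not isolated)
Conditions: n-BuLi, THF, −78 °C; then ClCO2Me, −78 to 0 °C
Reagents that add atoms: methyl chloroformate, COC(Cl)=O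
Why: Deprotonation of the terminal alkyne and C-acylation of the acetylide with a chloroformate is the standard entry to alk-2-ynoates.

Step 6
Reactants: 11 methyl (6E,8E)-6-methyldeca-6,8-dien-2-ynoate; 12 propan-2-ylmagnesium chloride
Product: 13 methyl (2E,6E,8E)-6-methyl-3-(propan-2-yl)deca-2,6,8-trienoate
Conditions: 12 (2.0 equiv), CuBr·SMe2 (1.0 equiv), THF, −78 °C; then MeOH at −78 °C, H2O
Reagents that add atoms: none
Why: Syn carbocupration (cuprate conjugate addition) of the ynoate at −78 °C and protonation of the alkenylcopper with retention should place isopropyl trans to the ester, the 2E geometry that later puts C5 cis to C8 on the epoxide.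

Step 7
Reactants: 13 methyl (2E,6E,8E)-6-methyl-3-(propan-2-yl)deca-2,6,8-trienoate
Product: 14 (2E,6E,8E)-6-methyl-3-(propan-2-yl)deca-2,6,8-trien-1-ol
Conditions: i-Bu2AlH (2.2 equiv), CH2Cl2, −78 °C; then aq KNaC4H4O6
Reagents that add atoms: none
Why: 1,2-Reduction of the enoate with i-Bu2AlH should give the allylic alcohol without touching the olefins.

Step 8
Reactants: 14 (2E,6E,8E)-6-methyl-3-(propan-2-yl)deca-2,6,8-trien-1-ol
Product: 15 [(2R,3R)-3-[(3E,5E)-3-methylhepta-3,5-dien-1-yl]-3-(propan-2-yl)oxiran-2-yl]methanol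
Conditions: Ti(OiPr)4 (10 mol %), D-(−)-diethyl tartrate (12 mol %), t-BuOOH, 4 Å molecular sieves, CH2Cl2, −20 °C
Reagents that add atoms: tert-butyl hydroperoxide, CC(C)(C)OO
Why: Sharpless asymmetric epoxidation should oxidise only the allylic-alcohol olefin, and the D-(−)-tartrate ligand should deliver oxygen to the face that gives the 2R,3R epoxide, which fixes C7 (R) for the rest of the route.

Step 9
Reactants: 15 the 2R,3R epoxy alcohol
Product: 16 (2S,3R)-3-[(3E,5E)-3-methylhepta-3,5-dien-1-yl]-3-(propan-2-yl)oxirane-2-carbaldehyde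
Conditions: Dess–Martin periodinane, NaHCO3, CH2Cl2, 0 °C to rt
Reagents that add atoms: none
Why: Dess–Martin oxidation of a primary epoxy alcohol should give the epoxy aldehyde under buffered conditions that leave the epoxide and the diene intact.

Step 10
Reactants: 16 the epoxy aldehyde
Product: 17 1-[(2R,3R)-3-[(3E,5E)-3-methylhepta-3,5-dien-1-yl]-3-(propan-2-yl)oxiran-2-yl]ethan-1-ol (both carbinol epimers)
Conditions: MeMgBr, THF, −78 °C; then H2O
Reagents that add atoms: methylmagnesium bromide, C[Mg]Br
Why: Grignard addition to the aldehyde at −78 °C should be much faster than epoxide opening, and the two carbinol epimers converge in the next step.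

Step 11
Reactants: 17 the epoxy carbinol
Product: 18 1-[(2S,3R)-3-[(3E,5E)-3-methylhepta-3,5-dien-1-yl]-3-(propan-2-yl)oxiran-2-yl]ethan-1-one
Conditions: Dess–Martin periodinane, NaHCO3, CH2Cl2, 0 °C to rt
Reagents that add atoms: none
Why: Dess–Martin oxidation of the secondary alcohol should give the epoxy methyl ketone, whose epoxide C–H is not enolisable.

Step 12
Reactants: 18 the epoxy methyl ketone
Product: 19 triethyl({1-[(2S,3R)-3-[(3E,5E)-3-methylhepta-3,5-dien-1-yl]-3-(propan-2-yl)oxiran-2-yl]ethenyl}oxy)silane
Conditions: Et3SiOTf (1.2 equiv), Et3N (3 equiv), CH2Cl2, −78 to 0 °C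
Reagents that add atoms: triethylsilyl trifluoromethanesulfonate, CC[Si](CC)(CC)OS(=O)(=O)C(F)(F)F
Why: Soft enolisation with a silyl triflate and amine should silylate the methyl side, the only enolisable side, while the excess amine keeps the medium non-acidic so that the epoxide survives.

Step 13
Reactants: 19 the epoxy enol silane
Product: 21 trans-fused hydroxy ketone (C1=C2; C5=O; 3α-methyl; 6α-H; 7β-OH; 7α-isopropyl; 10β-methyl), via C7 triethylsilyl ether 20 (not isolated)
Conditions: Et3SiOTf (0.1 equiv), CH2Cl2, −78 °C; then HF·pyridine, THF, 0 °C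
Reagents that add atoms: none
Why: Catalytic Et3SiOTf should silylate the epoxide oxygen, the C6–O bond (the one conjugated with the enol silane) should ionise toward a 2-(silyloxy)allyl cation C4–C5–C6 while the diene terminus C10 attacks C6 and the enol silane carbon C4 closes onto C3, and silyl transfer from the resulting C5 oxocarbenium ion to the next epoxide turns the catalyst over before HF·pyridine frees the C7 hydroxyl. The closest known reaction type is the Lewis-acid-catalysed intramolecular (4+3) cycloaddition of epoxy enol silanes with tethered dienes, a variant of the oxyallyl cation (4+3) cycloaddition that is also reached from alpha-halo ketones. Ring B (five-membered) closes through the C6–C10 bond as the three-atom tether C7–C8–C9 folds the diene onto the cation terminus, and ring A (seven-membered) closes by the (4+3) union of C4–C5–C6 with C10–C1–C2–C3 through C6–C10 and C3–C4. C7 is carried over from the epoxide; C6 is set by attack of C10 anti to the departing oxygen (inversion), which from the epoxide with C5 cis to C8 gives 6α-H trans to the 7β-oxygen; C10 is set by the fold of the tether with isopropyl and the diene arm pseudo-equatorial in the forming ring B (10β-methyl, trans fusion); C3 is set by suprafacial addition to the s-cis (E,E)-diene, which puts the C3 methyl anti to the C10 methyl (3β-H). The step needs ionisation at C6 and not at the tertiary C7, cycloaddition in preference to open-chain alkylation or (3+2) closure, and the trans ring fusion; the first rests on allylic stabilisation by the enol silane, the second on the concerted asynchronous pathway at −78 °C with C3 held within reach of C4 by the short tether, and the third on the C7 stereocentre, with C6 still epimerisable next to the ketone.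

Step 14
Reactants: 21 the hydroxy ketone
Product: 22 5α,7β-diol (C1=C2; 3α-methyl; 6α-H; 7α-isopropyl; 10β-methyl)
Conditions: Me4NBH(OAc)3 (5 equiv), MeCN/AcOH 1:1, −30 to −20 °C
Reagents that add atoms: none
Why: Evans–Saksena hydroxyl-directed reduction, in which the acetoxyborohydride bound to the C7 oxygen should deliver hydride to the β face of the C5 ketone through a six-membered chair, giving the 1,3-anti diol (5α-OH) that external hydride attack from the open α face would not give.

Step 15
Reactants: 22 the 5α,7β-diol; 23 3,4-dimethoxybenzoyl chloride (veratroyl chloride)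
Product: 24 5α-(3,4-dimethoxybenzoate) of 22 with free 7β-OH
Conditions: pyridine, DMAP (10 mol %), CH2Cl2, 0 °C to rt
Reagents that add atoms: none
Why: DMAP-catalysed acylation with the acid chloride should take the secondary C5 hydroxyl only, since the tertiary C7 hydroxyl flanked by isopropyl is inert under these conditions.

Step 16
Reactants: 24 the 5α-veratrate
Product: 25 1α,2α-epoxide of 24
Conditions: mCPBA, CH2Cl2/aq NaHCO3, 0 °C
Reagents that add atoms: 3-chloroperbenzoic acid, OOC(=O)c1cccc(Cl)c1
Why: Prilezhaev epoxidation of the cis-disubstituted C1=C2 olefin should occur on the α face, anti to the axial angular methyl on the adjacent C10, as with peracid attack next to angular methyl groups in fused terpenoid rings.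

Step 17
Reactants: 25 the 1α,2α-epoxide
Product: 28 1α,7β-diol 5α-(3,4-dimethoxybenzoate) with C2=C3, via hydroxy selenide 26 (not isolated), via selenoxide 27 (not isolated)
Conditions: PhSeSePh (0.75 equiv), NaBH4 (1.5 equiv), EtOH, reflux; then THF, 30% H2O2, 0 °C to rt
Reagents that add atoms: none
Why: Sharpless–Lauer epoxide-to-allylic-alcohol transposition, in which selenolate should open the epoxide at C2 rather than at the neopentyl C1 with inversion (2β-selenide, 1α-OH, a Fürst–Plattner opening), and the selenoxide should eliminate syn with the 3β-H and away from the carbinol to give C2=C3 and the 1α-allylic alcohol.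

Step 18
Reactants: 28 the allylic alcohol; 29 (2Z)-2-methylbut-2-enoic acid (angelic acid)
Product: 31 target CNP0142353.1, via mixed anhydride 30 (not isolated)
Conditions: 29, 2,4,6-trichlorobenzoyl chloride, Et3N, toluene, rt; then 28, 80 °C
Reagents that add atoms: none
Why: Yamaguchi esterification through the preformed mixed anhydride, run without DMAP, should acylate the secondary allylic C1 hydroxyl (the tertiary C7 hydroxyl stays free) while avoiding isomerisation of the angelate to the tiglate.

**Compound list**

1 | (2E)-but-2-enal (crotonaldehyde) | C/C=C/C=O | starting material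
2 | prop-1-en-2-ylmagnesium bromide | CC(=C)[Mg]Br | starting material
3 | (4E)-2-methylhexa-1,4-dien-3-ol (racemic) | C/C=C/C(O)C(C)=C | intermediate
4 | 1,1,1-triethoxyethane (triethyl orthoacetate) | CCOC(C)(OCC)OCC | starting material
5 | (4E)-3-(1,1-diethoxyethoxy)-2-methylhexa-1,4-diene (mixed orthoester) | CCOC(C)(OCC)OC(/C=C/C)C(C)=C | intermediate
6 | (4E)-3-[(1-ethoxyethenyl)oxy]-2-methylhexa-1,4-diene (ketene acetal) | C=C(OCC)OC(/C=C/C)C(C)=C | intermediate
7 | ethyl (4E,6E)-4-methylocta-4,6-dienoate | CCOC(=O)CC/C(C)=C/C=C/C | intermediate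
8 | (4E,6E)-4-methylocta-4,6-dienal | O=CCC/C(C)=C/C=C/C | intermediate
9 | (5E,7E)-5-methylnona-5,7-dien-1-yne | C#CCC/C(C)=C/C=C/C | intermediate
10 | lithium acetylide of 9 | [Li]C#CCC/C(C)=C/C=C/C | intermediate
11 | methyl (6E,8E)-6-methyldeca-6,8-dien-2-ynoate | COC(=O)C#CCC/C(C)=C/C=C/C | intermediate
12 | propan-2-ylmagnesium chloride | CC(C)[Mg]Cl | starting material
13 | methyl (2E,6E,8E)-6-methyl-3-(propan-2-yl)deca-2,6,8-trienoate | COC(=O)/C=C(/C(C)C)CC/C(C)=C/C=C/C | intermediate
14 | (2E,6E,8E)-6-methyl-3-(propan-2-yl)deca-2,6,8-trien-1-ol | OC/C=C(/C(C)C)CC/C(C)=C/C=C/C | intermediate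
15 | [(2R,3R)-3-[(3E,5E)-3-methylhepta-3,5-dien-1-yl]-3-(propan-2-yl)oxiran-2-yl]methanol | OC[C@H]1O[C@@]1(C(C)C)CC/C(C)=C/C=C/C | intermediate
16 | (2S,3R)-3-[(3E,5E)-3-methylhepta-3,5-dien-1-yl]-3-(propan-2-yl)oxirane-2-carbaldehyde | O=C[C@H]1O[C@@]1(C(C)C)CC/C(C)=C/C=C/C | intermediate
17 | 1-[(2R,3R)-3-[(3E,5E)-3-methylhepta-3,5-dien-1-yl]-3-(propan-2-yl)oxiran-2-yl]ethan-1-ol (both carbinol epimers) | CC(O)[C@H]1O[C@@]1(C(C)C)CC/C(C)=C/C=C/C | intermediate
18 | 1-[(2S,3R)-3-[(3E,5E)-3-methylhepta-3,5-dien-1-yl]-3-(propan-2-yl)oxiran-2-yl]ethan-1-one | CC(=O)[C@H]1O[C@@]1(C(C)C)CC/C(C)=C/C=C/C | intermediate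
19 | triethyl({1-[(2S,3R)-3-[(3E,5E)-3-methylhepta-3,5-dien-1-yl]-3-(propan-2-yl)oxiran-2-yl]ethenyl}oxy)silane | C=C(O[Si](CC)(CC)CC)[C@H]1O[C@@]1(C(C)C)CC/C(C)=C/C=C/C | intermediate
20 | trans-fused bicyclic ketone (route numbering): C1=C2, C5=O, 3α-methyl, 6α-H, 7α-(propan-2-yl), 7β-(triethylsilyloxy), 10β-methyl | C1=C[C@H](C)CC(=O)[C@@H]2[C@]1(C)CC[C@@]2(O[Si](CC)(CC)CC)C(C)C | intermediate
21 | trans-fused hydroxy ketone: C1=C2, C5=O, 3α-methyl, 6α-H, 7β-hydroxy, 7α-(propan-2-yl), 10β-methyl | C1=C[C@H](C)CC(=O)[C@@H]2[C@]1(C)CC[C@@]2(O)C(C)C | intermediate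
22 | 5α,7β-diol: C1=C2, 3α-methyl, 6α-H, 7α-(propan-2-yl), 10β-methyl | C1=C[C@H](C)C[C@H](O)[C@@H]2[C@]1(C)CC[C@@]2(O)C(C)C | intermediate
23 | 3,4-dimethoxybenzoyl chloride (veratroyl chloride) | COc1ccc(cc1OC)C(Cl)=O | starting material
24 | 5α-(3,4-dimethoxybenzoyloxy)-7β-ol: C1=C2, 3α-methyl, 6α-H, 7α-(propan-2-yl), 10β-methyl | C1=C[C@H](C)C[C@H](OC(=O)c3ccc(OC)c(OC)c3)[C@@H]2[C@]1(C)CC[C@@]2(O)C(C)C | intermediate
25 | 1α,2α-epoxide of 24 | O1[C@@H]2[C@H]1[C@H](C)C[C@H](OC(=O)c4ccc(OC)c(OC)c4)[C@@H]3[C@]2(C)CC[C@@]3(O)C(C)C | intermediate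
26 | 2β-(phenylselanyl)-1α,7β-diol 5α-(3,4-dimethoxybenzoate), 3α-methyl | O[C@@H]1[C@@H]([Se]c3ccccc3)[C@H](C)C[C@H](OC(=O)c4ccc(OC)c(OC)c4)[C@@H]2[C@]1(C)CC[C@@]2(O)C(C)C | intermediate
27 | selenoxide of 26 (either configuration at selenium) | O[C@@H]1[C@@H]([Se](=O)c3ccccc3)[C@H](C)C[C@H](OC(=O)c4ccc(OC)c(OC)c4)[C@@H]2[C@]1(C)CC[C@@]2(O)C(C)C | intermediate
28 | 1α,7β-diol 5α-(3,4-dimethoxybenzoate) with C2=C3: 3,10β-dimethyl, 6α-H, 7α-(propan-2-yl) | O[C@@H]1C=C(C)C[C@H](OC(=O)c3ccc(OC)c(OC)c3)[C@@H]2[C@]1(C)CC[C@@]2(O)C(C)C | intermediate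
29 | (2Z)-2-methylbut-2-enoic acid (angelic acid) | C/C=C(/C)C(=O)O | starting material
30 | (2Z)-2-methylbut-2-enoic 2,4,6-trichlorobenzoic anhydride | C/C=C(/C)C(=O)OC(=O)c1c(Cl)cc(Cl)cc1Cl | intermediate
31 | CNP0142353.1: 1α-[(2Z)-2-methylbut-2-enoyloxy]-5α-(3,4-dimethoxybenzoyloxy)-7β-hydroxy-3,10β-dimethyl-7α-(propan-2-yl), C2=C3, 6α-H (C1 R, C5 S, C6 S, C7 R, C10 S) | C/C=C(/C)C(=O)O[C@@H]1C=C(C)C[C@H](OC(=O)c2ccc(OC)c(OC)c2)[C@@H]2[C@]1(C)CC[C@@]2(O)C(C)C | target

**Step count and risks**

Total step count: 18. Longest linear sequence: 18 steps (1 to 31).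

Steps most likely to fail:

Step 13. The silylated epoxide may ionise at the tertiary C7 instead of C6, followed by a hydride or alkyl shift. The fully substituted diene terminus C10 may also react so slowly in the s-cis form that the cation is captured stepwise, ending in open-chain alkylation or (3+2) closure, and facial control at C10 may be lost. The fallback sets out from 18 and comes back at 20, and generates the same C4–C5–C6 oxyallyl cation from an α-chloro ketone under basic conditions without a Lewis acid. Epoxy ketone 18 would be cleaved reductively at the C6–O bond with SmI2 (THF/MeOH, −90 °C) to the β-hydroxy ketone (4S,7E,9E)-4-hydroxy-7-methyl-4-(propan-2-yl)undeca-7,9-dien-2-one F1, with C7 untouched. The tertiary hydroxyl would be silylated (Et3SiOTf, 2,6-lutidine) to the silyl ether F2. Its kinetic lithium enolate on the methyl side (LiN(i-Pr)2, THF, −78 °C) would be chlorinated with N-chlorosuccinimide to the chloromethyl ketone F3. Treatment of F3 with Et3N in CF3CH2OH (or NaOCH2CF3) should enolise toward C6 and expel chloride from C4, and the known intramolecular (4+3) cycloaddition of α-halo ketones with tethered dienes would then give 20, which is desilylated as in step 13.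

Step 16. Peracid attack may show poor facial selectivity, because the α face carries the C3 methyl and the C5 ester while the β face carries the angular methyl. The fallback sets out from 22 and comes back at 25, and uses the 5α-hydroxyl as a directing group before it is acylated. Diol 22 would be epoxidised with VO(acac)2 and t-BuOOH in CH2Cl2, the vanadium alkoxide at C5 delivering oxygen across ring A to the α face, to give the 1α,2α-epoxy-5α,7β-diol F4. Acylation of F4 with 23 (pyridine, DMAP) at the secondary hydroxyl would then give 25.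

Step 14. The hindered tertiary C7 hydroxyl may fail to exchange onto boron, so that no intramolecular hydride transfer takes place and the ketone is either recovered or reduced from the open α face. The fallback sets out from 21 and comes back at 22, and tethers the hydride covalently. Silylation of 21 with chlorodi(propan-2-yl)silane (imidazole, DMAP, DMF) would give the hydridosilyl ether F5. SnCl4-catalysed intramolecular hydrosilylation of the C5 ketone, known to give 1,3-anti products, would give the cyclic di(propan-2-yl)silylene derivative F6 of the 5α,7β-diol. HF·pyridine would then release 22.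

**Further compounds**

F1 | step 13 | (4S,7E,9E)-4-hydroxy-7-methyl-4-(propan-2-yl)undeca-7,9-dien-2-one | CC(=O)C[C@](O)(C(C)C)CC/C(C)=C/C=C/C
F2 | step 13 | (4S,7E,9E)-7-methyl-4-(propan-2-yl)-4-(triethylsilyloxy)undeca-7,9-dien-2-one | CC(=O)C[C@](O[Si](CC)(CC)CC)(C(C)C)CC/C(C)=C/C=C/C
F3 | step 13 | (4S,7E,9E)-1-chloro-7-methyl-4-(propan-2-yl)-4-(triethylsilyloxy)undeca-7,9-dien-2-one | ClCC(=O)C[C@](O[Si](CC)(CC)CC)(C(C)C)CC/C(C)=C/C=C/C
F4 | step 16 | 1α,2α-epoxy-5α,7β-diol: 3α-methyl, 6α-H, 7α-(propan-2-yl), 10β-methyl | O1[C@@H]2[C@H]1[C@H](C)C[C@H](O)[C@@H]3[C@]2(C)CC[C@@]3(O)C(C)C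
F5 | step 14 | 7β-[di(propan-2-yl)silyl] ether of 21 | C1=C[C@H](C)CC(=O)[C@@H]2[C@]1(C)CC[C@@]2(O[SiH](C(C)C)C(C)C)C(C)C
F6 | step 14 | cyclic 5α,7β-O,O-di(propan-2-yl)silylene derivative of 22 | C1=C[C@H](C)C[C@H](O3)[C@@H]2[C@]1(C)CC[C@@]2(O[Si]3(C(C)C)C(C)C)C(C)C
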